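# Synthesis proposal for CNP0137407.10: ring expansion of a cyclotene-derived 5-7 diol to the (Z,Z)-cyclodecadienedione

## The problem

The target is a ten-membered carbocycle (C1–C10) with two Z trisubstituted olefins, C1=C10 (methyl C14) and C4=C5 (methyl C15), and a trans-fused α-methylene-γ-butyrolactone across C6–C7 (O on C6; C11, C12 and the methylene C13 on C7). The ring carries five stereocentres (3S, 6R, 7R, 8R, 9R): an acetate at C3, a free hydroxyl at C8 and a (2R,3R)-2,3-epoxy-2-methylbutanoate at C9. C6, C7 and C8 form a contiguous syn,syn triad that can be built on an open chain. C9 is vicinal to C8 in the syn sense, which is the Felkin–Anh sense for hydride addition to a C9 ketone, whereas C3 is insulated by the C4=C5 olefin and needs reagent control. Closing a ten-membered ring directly is unfavourable, and each Z trisubstituted olefin made on an open chain would need its own selective method. Three like oxygens (C3, C8, C9) must end as three different functions, and O8 lies γ to C12 just as O6 does, so O8 must stay masked while the lactone forms. The exocyclic enoate is a Michael acceptor, the glycidic ester and the allylic acetate do not tolerate strong acid, and neither ester tolerates enolate chemistry, which fixes the order of the last steps. The enabling feature is that C3 and C9 are 1,5-related through C2, C1 and C10: a C3–C9 bond turns the macrocycle into a cyclopentene (C3, C2, C1, C10, C9) fused to a cycloheptene (C3 to C9 through C4–C8), where both olefins are cis by ring size, and that bond is the bond of a 1,2-diol once C3 and C9 are ketones.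

## Retrosynthesis

**Ester and ether C–O bonds (42 ⇒ 41 ⇒ 39 + 24; 39 ⇒ 38).** The last bonds cut are O8–CH2 of a (2-naphthylmethoxy)methyl ether, the C9 ester and the C3 acetate. The esters are placed last because neither survives the lactone enolate needed for C13. The acetal-type O8 group is dictated by the α-alkoxyalkyllithium used earlier, and the naphthylmethyl variant is chosen over a methoxymethyl ether because it leaves under neutral oxidation, which the epoxy ester tolerates. The forward steps must tell the C3 hydroxyl from the more hindered C9 hydroxyl of 38. Acid 24 comes from angelic acid 21 through 22 and epoxy alcohol 23 by asymmetric epoxidation.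

**C11=C13 and the lactone C12–O6 bond (38 ⇒ 37 ⇒ 33 ⇒ 32 ⇒ 31).** The methylene is cut as an iminium electrophile on the lactone enolate, and the lactone as a C12 acetal plus a silylated O6. Carrying the lactone earlier is not possible, since it would not survive the organolithium of step 15, and a free C6 hydroxyl next to a C3 ketone would close to a transannular hemiketal. Precursor 31 is a ten-membered ring with three silyl ethers and an acetal. The forward sequence needs one acid step that frees only O6 and C12.

**C3–H and C9–H (31 ⇒ 30 ⇒ 29).** Both carbinols are traced to enone carbonyls. This removes two stereocentres and leaves a dione whose two carbonyls are each flanked by an α-methylalkenyl group. One oxazaborolidine enantiomer should serve both, with reagent control at C3 and reagent plus Felkin–Anh control at C9.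

**C3–C9 (29 ⇒ 28, the key disconnection).** Reconnecting the two carbonyl carbons as a 1,2-diol gives the cis-fused bicyclo[5.3.0]decadienediol 28. Against cutting a ring C–C bond of the macrocycle directly, this cut leaves no medium ring to close and no olefin geometry to control. The forward reaction only has to cleave a cis glycol.

**C4=C5 (28 ⇒ 27).** The cycloheptene is opened by ring-closing metathesis to a cyclopentenediol with an isopropenyl arm on C3 and a vinyl-terminated arm on C9. Cutting here rather than at C8–C9 keeps C8–C9 for the convergent fragment union. The forward step must close a trisubstituted olefin next to a fully substituted carbon.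

**C8–C9 (27 ⇒ 20 + 7).** This is the most convergent cut: stannane 20 carries C5–C8, C11, C12 and all three chain stereocentres, and enone 7 carries C1–C4, C9, C10 and both methyls. The forward step needs tin–lithium exchange with retention at C8 and addition to C9 anti to the C3 silyloxy group, so that the two arms end up cis. Enone 7 can be racemic because C3 and C9 are erased in step 17.

**Enone 7 (7 ⇒ 6 ⇒ 5 ⇒ 2 + 3; 2 ⇒ 1).** Cyclotene 1 supplies C2, C1, C10, C14 and both oxygenated carbons. The C3–C4 bond comes from isopropenylmagnesium bromide 3 on methyl ether 2, and C1=C10 from a Saegusa–Ito oxidation of bis-silyl compound 6.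

**Stannane 20 (20 ⇒ 18 ⇒ 17 ⇒ 16 ⇒ 15 ⇒ 12 + 13; 12 ⇒ 9 + 10; 9 ⇒ 8).** C8–Sn is cut to aldehyde 18 (Felkin–Anh addition gives the 7,8-syn relationship). C6–C7 is cut by an Evans syn aldol between imide 12 and acrolein 13, which sets C6 and C7. Imide 12 comes from acid 9 (from commercial ester 8) and oxazolidinone 10.

## Roads not taken

Alternative 1: The cut is C9–C10. In the forward direction CrCl2 with catalytic NiCl2 would join a C10 (Z)-alkenyl iodide to a C9 aldehyde on an open chain that already holds the α-methylene lactone and the C3 acetate, giving A1.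
- Merits: A1 is two steps from the target (C9 esterification, silyl removal), against nine steps after the key step here; the assembly is more convergent; C3 is set on an open chain.
- Weak points: the ten-membered ring is closed directly, needing high dilution and a large excess of divalent chromium; both Z trisubstituted olefins, one as an alkenyl iodide, must be made stereoselectively on the chain; the C9 configuration is decided during a medium-ring closure and is hard to predict.
- Comparison: Alternative 1 is better in endgame length. The chosen plan sets against this that no macrocyclisation is needed, both Z geometries come from small rings, and C9 is set by a reduction whose reagent and substrate preferences agree.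

Alternative 2: The cut is C6–C7 with O reconnected to C13, which expands the carbocycle to a thirteen-membered cyclic diallylic ether stannylated at C6. Tin–lithium exchange with n-C4H9Li would trigger a [2,3]-Wittig shift that forms C6–C7, frees the C6 hydroxyl, creates C11=C13 and contracts the ring, giving A2.
- Merits: one step makes a ring C–C bond, two stereocentres and the methylene carbon, so no enolate methylenation is needed; a thirteen-membered ether is easier to close than a ten-membered carbocycle.
- Weak points: two ring-forming events are needed; both Z olefins again come from open-chain chemistry; the C6/C7 outcome depends on the carbanion configuration and the allyl ether geometry through a transannular transition state; a [1,2]-shift can compete; A2 still needs PMB removal, oxidation to the lactone and differentiation of three silyl ethers.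
- Comparison: Alternative 2 is better in how it delivers C13. The chosen plan sets C6 and C7 by an auxiliary aldol of established reliability and never has to control olefin geometry.

Alternative 3: The cut is C8–C9. SmI2 would reduce a C8 aldehyde and a C9 (Z)-enal on an open chain to ketyls that couple, giving diol A3 with the ring and both carbinol centres.
- Merits: two stereocentres and the ring form in one step, with no protecting groups on O8 and O9 beforehand; the chosen key step forms no stereocentre at all.
- Weak points: the enal ketyl is an allyl-type radical anion, so the C1=C10 geometry can be lost and coupling can occur at C1; samarium-bridged closures of small rings favour the cis diol, whereas the target needs the trans (8,9-threo) arrangement; the two hydroxyls of A3 must then be told apart for selective C9 acylation; the methylene must be added afterwards because SmI2 reduces such enoates.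
- Comparison: Alternative 3 could be shorter in the longest linear sequence. The chosen plan sets against this secure olefin geometry and separate, individually controllable events for C8 (stannylation) and C9 (reduction).

Key step: step 17

## Remarks on the chemistry

- Enone 7 is used as the racemate. Each enantiomer should add the alkyllithium anti to its silyloxy group, so 26, 27 and 28 are pairs of cis diastereomers differing at C3 and C9 together. Names and SMILES show the (3S,9R) member; the (3R,9S) member is carried along, and both give the single dione 29.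
- Chloromethyl naphthalen-2-ylmethyl ether is taken to be a catalogue reagent.
- Locants C1–C15 in the text are those defined in the first section. Systematic names use their own numbering, and the C7 descriptor reads S in 32–41 only because of the sequence rule (same geometry as 7R in 42).

## Route

Step 1
Reactants: 1 cyclotene (2-hydroxy-3-methylcyclopent-2-en-1-one)
Product: 2 2-methoxy-3-methylcyclopent-2-en-1-one
Conditions: Me2SO4, K2CO3, acetone, reflux
Reagents that add atoms: dimethyl sulfate, COS(=O)(=O)OC
Why: O-Alkylation of the enolised 1,2-diketone (Williamson ether synthesis) leaves the C3 carbonyl free for addition and masks C9 as an enol ether.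

Step 2
Reactants: 2 2-methoxy-3-methylcyclopent-2-en-1-one; 3 isopropenylmagnesium bromide
Product: 5 2-hydroxy-5-methyl-2-(prop-1-en-2-yl)cyclopentan-1-one (racemic), via carbinol enol ether 4 (not isolated)
Conditions: THF, −78 to 0 °C; then 1 M HCl, THF, 0 °C
Reagents that add atoms: water, O
Why: Grignard 1,2-addition forms C3–C4, and dilute acid then hydrolyses the enol ether to the C9 ketone (an acyloin). C3 forms racemic, which is harmless because it becomes a carbonyl carbon in step 17.

Step 3
Reactants: 5 2-hydroxy-5-methyl-2-(prop-1-en-2-yl)cyclopentan-1-one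
Product: 6 3-methyl-1-(prop-1-en-2-yl)-1,2-bis[(trimethylsilyl)oxy]cyclopent-2-ene (racemic)
Conditions: Me3SiOTf (2.5 equiv), Et3N, CH2Cl2, 0 °C
Reagents that add atoms: trimethylsilyl trifluoromethanesulfonate, C[Si](C)(C)OS(=O)(=O)C(F)(F)F
Why: Soft enolisation and silylation; C10 is the only enolisable α-carbon (C3 is quaternary), so one silyl enol ether forms while the tertiary hydroxyl is capped in the same operation.

Step 4
Reactants: 6 bis-silyl compound
Product: 7 2-methyl-5-(prop-1-en-2-yl)-5-[(trimethylsilyl)oxy]cyclopent-2-en-1-one (racemic)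
Conditions: Pd(OAc)2 (10 mol %), O2 (1 atm), DMSO, rt
Reagents that add atoms: none
Why: Saegusa–Ito oxidation: the enolate bound to divalent palladium loses a β-hydrogen from the ring methylene C1 to give the conjugated endocyclic C1=C10 enone. The tertiary silyl ether is not affected.

Step 5
Reactants: 8 methyl 4,4-dimethoxybutanoate
Product: 9 4,4-dimethoxybutanoic acid
Conditions: LiOH·H2O, THF/H2O, 0 °C to rt; then 1 M HCl to pH 4, 0 °C
Reagents that add atoms: lithium hydroxide, [Li+].[OH-]
Why: Ester saponification; careful acidification keeps the acetal intact, and the acid is used at once.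

Step 6
Reactants: 9 4,4-dimethoxybutanoic acid; 10 (4S)-4-benzyl-1,3-oxazolidin-2-one
Product: 12 (4S)-4-benzyl-3-(4,4-dimethoxybutanoyl)-1,3-oxazolidin-2-one, via mixed pivalic anhydride 11 (not isolated)
Conditions: t-BuCOCl, Et3N, THF, −20 °C; then 10, LiCl, −20 °C to rt
Reagents that add atoms: none
Why: N-Acylation of the auxiliary through a mixed anhydride under mild, non-acidic conditions that suit the acetal.

Step 7
Reactants: 12 acyl oxazolidinone; 13 acrolein
Product: 15 (4S)-4-benzyl-3-[(2S,3R)-2-(2,2-dimethoxyethyl)-3-hydroxypent-4-enoyl]-1,3-oxazolidin-2-one, via boron enolate 14 (not isolated)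
Conditions: n-Bu2BOTf, i-Pr2NEt, CH2Cl2, −78 to 0 °C; 13, −78 to 0 °C; then pH 7 buffer, MeOH, H2O2
Reagents that add atoms: none
Why: Evans syn aldol: the (Z)-boron enolate reacts through a chair transition state on the face away from the benzyl group, forming C6–C7 and setting C6 and C7 (syn) in the sense needed for 6R,7R of the target.

Step 8
Reactants: 15 aldol adduct
Product: 16 (2S,3R)-2-(2,2-dimethoxyethyl)-3-hydroxy-N-methoxy-N-methylpent-4-enamide
Conditions: MeNHOMe·HCl, AlMe3, CH2Cl2, −10 °C to rt
Reagents that add atoms: N,O-dimethylhydroxylamine hydrochloride, CNOC.Cl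
Why: Aluminium amide transamination of the β-hydroxy imide gives the Weinreb amide and returns the auxiliary, without epimerising C7.

Step 9
Reactants: 16 Weinreb amide
Product: 17 (2S,3R)-2-(2,2-dimethoxyethyl)-N-methoxy-N-methyl-3-[(triethylsilyl)oxy]pent-4-enamide
Conditions: Et3SiCl, imidazole, DMF, 0 °C to rt
Reagents that add atoms: chlorotriethylsilane, CC[Si](Cl)(CC)CC
Why: Silyl protection of the secondary allylic alcohol; the chloride with imidazole is used because silyl triflates can attack dimethyl acetals.

Step 10
Reactants: 17 silylated Weinreb amide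
Product: 18 (2S,3R)-2-(2,2-dimethoxyethyl)-3-[(triethylsilyl)oxy]pent-4-enal
Conditions: i-Bu2AlH, THF, −78 °C; aqueous potassium sodium tartrate
Reagents that add atoms: none
Why: Weinreb amide reduction stops at the chelated hemiaminal, so the aldehyde appears only on work-up and the α-centre C7 is not epimerised.

Step 11
Reactants: 18 aldehyde
Product: 20 tributyl[(1S,2S,3R)-2-(2,2-dimethoxyethyl)-1-{[(naphthalen-2-yl)methoxy]methoxy}-3-[(triethylsilyl)oxy]pent-4-en-1-yl]stannane, via hydroxystannane 19 (not isolated)
Conditions: Bu3SnLi (from Bu3SnH, LiN(i-Pr)2), THF, −78 °C; NH4Cl; then 2-NpCH2OCH2Cl, i-Pr2NEt, CH2Cl2, 0 °C to rt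
Reagents that add atoms: tributyltin hydride, CCCC[SnH](CCCC)CCCC; chloromethyl naphthalen-2-ylmethyl ether, ClCOCc1ccc2ccccc2c1
Why: Stannyl anion addition to the aldehyde, then immediate acetal protection of the labile α-hydroxystannane. Felkin–Anh attack anti to the C6 branch should place O8 syn to the C7 side chain (C8 as needed), and the minor C8 epimer is removed by chromatography.

Step 12
Reactants: 21 angelic acid
Product: 22 (2Z)-2-methylbut-2-en-1-ol
Conditions: LiAlH4, Et2O, 0 °C to rt
Reagents that add atoms: none
Why: Hydride reduction of the acid to the allylic alcohol with the Z geometry retained.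

Step 13
Reactants: 22 (2Z)-2-methylbut-2-en-1-ol
Product: 23 [(2S,3R)-2,3-dimethyloxiran-2-yl]methanol
Conditions: Ti(O-i-Pr)4 (cat.), L-(+)-diethyl tartrate (cat.), t-BuOOH, 4 Å sieves, CH2Cl2, −20 °C
Reagents that add atoms: tert-butyl hydroperoxide, CC(C)(C)OO
Why: Sharpless asymmetric epoxidation: the titanium tartrate complex delivers oxygen to the face that gives the 2S epoxy alcohol, and the Z olefin fixes the cis relation of C3-methyl and CH2OH.

Step 14
Reactants: 23 epoxy alcohol
Product: 24 (2R,3R)-2,3-dimethyloxirane-2-carboxylic acid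
Conditions: RuCl3·xH2O (cat.), NaIO4, MeCN/EtOAc/H2O, rt
Reagents that add atoms: sodium periodate, [Na+].[O-]I(=O)(=O)=O; water, O
Why: Ruthenium tetroxide oxidation of the primary alcohol to the acid leaves the epoxide intact; the C2 descriptor changes to R only through the sequence rule.

Step 15
Reactants: 20 stannane; 7 enone (racemic, 2 equiv)
Product: 27 cis diene-diol (C3,C9-diol with isopropenyl on C3 and the C5–C8 chain on C9), via alkyllithium 25 (not isolated), via silyl ether adduct 26 (not isolated)
Conditions: n-BuLi, THF, −78 °C, 10 min; 7, −78 °C; then MeOH, K2CO3, 0 °C to rt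
Reagents that add atoms: none
Why: Tin–lithium exchange gives the configurationally stable α-alkoxyalkyllithium, which adds 1,2 to the non-enolisable C9 ketone with retention at C8, forming C8–C9. Attack anti to the C3 silyloxy group (polar Felkin–Anh preference reinforced by the silyl group) puts the two alkenyl arms and the two oxygens cis. Brief exchange at −78 °C guards against 1,4-silyl migration, and methanolysis removes only the tertiary trimethylsilyl ether.

Step 16
Reactants: 27 cis diene-diol
Product: 28 cis-fused bicyclo[5.3.0]deca-2,8-diene-1,7-diol (C3,C9-diol)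
Conditions: second-generation Hoveyda–Grubbs catalyst RuCl2(H2IMes)(=CH-C6H4-2-O-i-Pr) (10 mol %), 1,4-benzoquinone (10 mol %), toluene (5 mM), 80 °C
Reagents that add atoms: none
Why: Ring-closing olefin metathesis: the carbene loads at the monosubstituted C5 vinyl group and closes onto the isopropenyl group to form the seven-membered ring with C4=C5. The olefin is necessarily cis in that ring, and the cis arms from step 15 allow closure.

Step 17
Reactants: 28 cis-fused bicyclic diol
Product: 29 (2Z,6Z,8R,9R,10R)-9-(2,2-dimethoxyethyl)-2,6-dimethyl-10-{[(naphthalen-2-yl)methoxy]methoxy}-8-[(triethylsilyl)oxy]cyclodeca-2,6-diene-1,5-dione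
Conditions: Pb(OAc)4 (1.2 equiv), CH2Cl2, −20 to 0 °C; filtration through silica
Reagents that add atoms: none
Why: Criegee glycol cleavage: the cis ring-fusion diol exchanges two acetates on tetravalent lead to give a five-membered cyclic lead diester, which collapses in a concerted two-electron fragmentation that breaks C3–C9, forms the C3 and C9 carbonyls and releases divalent lead. The closest known reaction type is the lead tetraacetate or periodate cleavage of fused-ring 1,2-diols to medium-ring diketones. No ring is closed by bond formation: the ten-membered ring is the periphery of the bicyclo[5.3.0] skeleton and appears when the zero-atom bridge is cut, so no dilution is needed. No stereocentre is formed; C3 and C9 become trigonal, so both cis diastereomers of 28 give the same dione, and C6, C7 and C8 are untouched. The selectivity needed is chemoselectivity for the glycol over the olefins, the naphthylmethyl ether and the acetal, secured by the fast cyclic-ester pathway at low temperature, which requires the cis diol set in step 15. The Z geometry of C1=C10 and C4=C5 was fixed by the five- and seven-membered rings and cannot change in a fragmentation that leaves both π bonds alone. Work-up is base-free and cold because the C2 methylene of 29 lies between the C3 ketone and the C1=C10 enone.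

Step 18
Reactants: 29 dione
Product: 30 (1R,2Z,5S,6Z,8R,9R,10R)-9-(2,2-dimethoxyethyl)-2,6-dimethyl-10-{[(naphthalen-2-yl)methoxy]methoxy}-8-[(triethylsilyl)oxy]cyclodeca-2,6-diene-1,5-diol
Conditions: (R)-2-methyl-CBS-oxazaborolidine (0.4 equiv), catecholborane (4 equiv), toluene, −78 °C; then MeOH, aq. NaOH wash
Reagents that add atoms: none
Why: Corey–Bakshi–Shibata reduction of both enones: the catalyst binds each carbonyl anti to its α-methylalkenyl group, and the (R)-catalyst should give 3S and 9R. At C9 this sense agrees with Felkin–Anh control from C8 (8,9-syn). Both alkoxides stay borylated until work-up, which prevents transannular hemiketal formation.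

Step 19
Reactants: 30 diol
Product: 31 3,9-bis(tert-butyldimethylsilyl) ether of 30
Conditions: t-BuMe2SiOTf (2.5 equiv), 2,6-lutidine, CH2Cl2, −78 °C
Reagents that add atoms: tert-butyldimethylsilyl trifluoromethanesulfonate, CC(C)(C)[Si](C)(C)OS(=O)(=O)C(F)(F)F
Why: Silylation of both allylic alcohols, including the hindered C9 hydroxyl; the low temperature spares the dimethyl acetal and the triethylsilyl ether.

Step 20
Reactants: 31 tris-silyl ether acetal
Product: 32 6,12-lactol (mixture of C12 anomers)
Conditions: AcOH/THF/H2O (3:1:1), rt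
Reagents that add atoms: water, O
Why: Mild acid removes the triethylsilyl group from O6 and hydrolyses the acetal; the aldehyde is trapped by the C6 hydroxyl as the five-membered lactol. The secondary tert-butyldimethylsilyl ethers and the O8 acetal are stable, and O8 cannot compete for C12.

Step 21
Reactants: 32 lactol
Product: 33 (3aS,4R,5R,6Z,9S,10Z,11aR)-5,9-bis[(tert-butyldimethylsilyl)oxy]-6,10-dimethyl-4-{[(naphthalen-2-yl)methoxy]methoxy}-3a,4,5,8,9,11a-hexahydrocyclodeca[b]furan-2(3H)-one
Conditions: (n-Pr4N)RuO4 (5 mol %), N-methylmorpholine N-oxide, 4 Å sieves, CH2Cl2, rt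
Reagents that add atoms: none
Why: Perruthenate-catalysed oxidation of the lactol to the trans-fused γ-lactone; no other oxidisable hydroxyl is present.

Step 22
Reactants: 33 lactone
Product: 37 α-methylene lactone (3-methylidene derivative of 33), via lithium enolate 34 (not isolated), via Mannich base 35 (not isolated), via ammonium iodide 36 (not isolated)
Conditions: LiN(i-Pr)2, THF, −78 °C; CH2=NMe2+ I−, −78 °C to rt; then MeI, MeOH, rt; then NaHCO3, CH2Cl2/H2O
Reagents that add atoms: N,N-dimethylmethyleneiminium iodide, C=[N+](C)C.[I-]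
Why: Mannich reaction of the lactone enolate with Eschenmoser's salt, N-methylation and E1cB elimination give the exocyclic C11=C13 olefin. The C11 stereocentre formed on the way is destroyed again.

Step 23
Reactants: 37 bis-silyl α-methylene lactone
Product: 38 (3aS,4R,5R,6Z,9S,10Z,11aR)-5,9-dihydroxy-6,10-dimethyl-3-methylidene-4-{[(naphthalen-2-yl)methoxy]methoxy}-3a,4,5,8,9,11a-hexahydrocyclodeca[b]furan-2(3H)-one
Conditions: HF·pyridine, pyridine, THF, 0 °C to rt
Reagents that add atoms: none
Why: Buffered fluoride desilylation frees the C3 and C9 hydroxyls without adding a nucleophile to the exocyclic enoate.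

Step 24
Reactants: 38 diol
Product: 39 (3aS,4R,5R,6Z,9S,10Z,11aR)-5-hydroxy-6,10-dimethyl-3-methylidene-4-{[(naphthalen-2-yl)methoxy]methoxy}-2-oxo-2,3,3a,4,5,8,9,11a-octahydrocyclodeca[b]furan-9-yl acetate
Conditions: Ac2O (1.05 equiv), pyridine, CH2Cl2, −20 to 0 °C
Reagents that add atoms: acetic anhydride, CC(=O)OC(C)=O
Why: Selective acetylation by steric differentiation: the C3 hydroxyl has a methylene neighbour, whereas the C9 hydroxyl is flanked by the branched, acetal-bearing C8 and should react much more slowly without an acyl-transfer catalyst.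

Step 25
Reactants: 39 hydroxy acetate; 24 (2R,3R)-2,3-dimethyloxirane-2-carboxylic acid
Product: 41 (3aS,4R,5R,6Z,9S,10Z,11aR)-9-(acetyloxy)-6,10-dimethyl-3-methylidene-4-{[(naphthalen-2-yl)methoxy]methoxy}-2-oxo-2,3,3a,4,5,8,9,11a-octahydrocyclodeca[b]furan-5-yl (2R,3R)-2,3-dimethyloxirane-2-carboxylate, via mixed anhydride 40 (not isolated)
Conditions: 24, 2,4,6-Cl3C6H2COCl, Et3N, toluene, rt; then 39, DMAP, toluene, rt
Reagents that add atoms: none
Why: Yamaguchi esterification forces acylation of the hindered C9 hydroxyl. The acid has no α-hydrogen, so its stereocentres cannot epimerise, and the conditions leave the epoxide and the enoate intact.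

Step 26
Reactants: 41 protected ester
Product: 42 CNP0137407.10, (3aR,4R,5R,6Z,9S,10Z,11aR)-9-(acetyloxy)-4-hydroxy-6,10-dimethyl-3-methylidene-2-oxo-2,3,3a,4,5,8,9,11a-octahydrocyclodeca[b]furan-5-yl (2R,3R)-2,3-dimethyloxirane-2-carboxylate
Conditions: DDQ, CH2Cl2/pH 7 phosphate buffer (10:1), 0 °C to rt
Reagents that add atoms: none
Why: Oxidative cleavage of the naphthylmethyl acetal: hydride abstraction at the benzylic carbon, hydrolysis to the aldehyde and loss of formaldehyde from the hemiformal free the C8 hydroxyl. The neutral medium protects the epoxy ester, the allylic acetate and the enoate and avoids acyl migration from O9 to O8.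

## Compound list

1 | cyclotene, 2-hydroxy-3-methylcyclopent-2-en-1-one | CC1=C(O)C(=O)CC1 | starting material
2 | 2-methoxy-3-methylcyclopent-2-en-1-one | COC1=C(C)CCC1=O | intermediate
3 | isopropenylmagnesium bromide | CC(=C)[Mg]Br | starting material
4 | 2-methoxy-3-methyl-1-(prop-1-en-2-yl)cyclopent-2-en-1-ol (racemic; formed as its bromomagnesium alkoxide) | COC1=C(C)CCC1(O)C(C)=C | intermediate
5 | 2-hydroxy-5-methyl-2-(prop-1-en-2-yl)cyclopentan-1-one (racemic; both C5 epimers) | CC1CCC(O)(C(C)=C)C1=O | intermediate
6 | 3-methyl-1-(prop-1-en-2-yl)-1,2-bis[(trimethylsilyl)oxy]cyclopent-2-ene (racemic) | CC1=C(O[Si](C)(C)C)C(O[Si](C)(C)C)(C(C)=C)CC1 | intermediate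
7 | 2-methyl-5-(prop-1-en-2-yl)-5-[(trimethylsilyl)oxy]cyclopent-2-en-1-one (racemic) | CC1=CCC(O[Si](C)(C)C)(C(C)=C)C1=O | intermediate
8 | methyl 4,4-dimethoxybutanoate | COC(OC)CCC(=O)OC | starting material
9 | 4,4-dimethoxybutanoic acid | COC(OC)CCC(O)=O | intermediate
10 | (4S)-4-benzyl-1,3-oxazolidin-2-one | O=C1N[C@@H](Cc2ccccc2)CO1 | starting material
11 | 4,4-dimethoxybutanoic pivalic anhydride | COC(OC)CCC(=O)OC(=O)C(C)(C)C | intermediate
12 | (4S)-4-benzyl-3-(4,4-dimethoxybutanoyl)-1,3-oxazolidin-2-one | COC(OC)CCC(=O)N1[C@@H](Cc2ccccc2)COC1=O | intermediate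
13 | acrolein, prop-2-enal | C=CC=O | starting material
14 | (Z)-dibutylboron enolate of 12 | CCCCB(CCCC)O/C(=C\CC(OC)OC)N1[C@@H](Cc2ccccc2)COC1=O | intermediate
15 | (4S)-4-benzyl-3-[(2S,3R)-2-(2,2-dimethoxyethyl)-3-hydroxypent-4-enoyl]-1,3-oxazolidin-2-one | C=C[C@@H](O)[C@H](CC(OC)OC)C(=O)N1[C@@H](Cc2ccccc2)COC1=O | intermediate
16 | (2S,3R)-2-(2,2-dimethoxyethyl)-3-hydroxy-N-methoxy-N-methylpent-4-enamide | C=C[C@@H](O)[C@H](CC(OC)OC)C(=O)N(C)OC | intermediate
17 | (2S,3R)-2-(2,2-dimethoxyethyl)-N-methoxy-N-methyl-3-[(triethylsilyl)oxy]pent-4-enamide | C=C[C@@H](O[Si](CC)(CC)CC)[C@H](CC(OC)OC)C(=O)N(C)OC | intermediate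
18 | (2S,3R)-2-(2,2-dimethoxyethyl)-3-[(triethylsilyl)oxy]pent-4-enal | C=C[C@@H](O[Si](CC)(CC)CC)[C@H](CC(OC)OC)C=O | intermediate
19 | (1S,2S,3R)-2-(2,2-dimethoxyethyl)-1-(tributylstannyl)-3-[(triethylsilyl)oxy]pent-4-en-1-ol | C=C[C@@H](O[Si](CC)(CC)CC)[C@H](CC(OC)OC)[C@@H](O)[Sn](CCCC)(CCCC)CCCC | intermediate
20 | tributyl[(1S,2S,3R)-2-(2,2-dimethoxyethyl)-1-{[(naphthalen-2-yl)methoxy]methoxy}-3-[(triethylsilyl)oxy]pent-4-en-1-yl]stannane | C=C[C@@H](O[Si](CC)(CC)CC)[C@H](CC(OC)OC)[C@@H](OCOCc1ccc2ccccc2c1)[Sn](CCCC)(CCCC)CCCC | intermediate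
21 | angelic acid, (2Z)-2-methylbut-2-enoic acid | C/C=C(/C)C(O)=O | starting material
22 | (2Z)-2-methylbut-2-en-1-ol | C/C=C(/C)CO | intermediate
23 | [(2S,3R)-2,3-dimethyloxiran-2-yl]methanol | OC[C@]1(C)O[C@@H]1C | intermediate
24 | (2R,3R)-2,3-dimethyloxirane-2-carboxylic acid | OC(=O)[C@]1(C)O[C@@H]1C | intermediate
25 | [(1S,2R,3R)-2-(2,2-dimethoxyethyl)-1-{[(naphthalen-2-yl)methoxy]methoxy}-3-[(triethylsilyl)oxy]pent-4-en-1-yl]lithium | C=C[C@@H](O[Si](CC)(CC)CC)[C@H](CC(OC)OC)[C@@H](OCOCc1ccc2ccccc2c1)[Li] | intermediate
26 | 27 with the C3 hydroxyl as its trimethylsilyl ether (formed as the lithium C9 alkoxide; with its 3R,9S diastereomer) | CC1=CC[C@](O[Si](C)(C)C)(C(C)=C)[C@]1(O)[C@H](OCOCc2ccc3ccccc3c2)[C@@H](CC(OC)OC)[C@H](O[Si](CC)(CC)CC)C=C | intermediate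
27 | (1S,2R)-2-[(1R,2R,3R)-2-(2,2-dimethoxyethyl)-1-{[(naphthalen-2-yl)methoxy]methoxy}-3-[(triethylsilyl)oxy]pent-4-en-1-yl]-3-methyl-1-(prop-1-en-2-yl)cyclopent-3-ene-1,2-diol (cis diol; with its 1R,2S diastereomer) | CC1=CC[C@](O)(C(C)=C)[C@]1(O)[C@H](OCOCc2ccc3ccccc3c2)[C@@H](CC(OC)OC)[C@H](O[Si](CC)(CC)CC)C=C | intermediate
28 | (1S,4R,5R,6R,7R)-5-(2,2-dimethoxyethyl)-2,8-dimethyl-6-{[(naphthalen-2-yl)methoxy]methoxy}-4-[(triethylsilyl)oxy]bicyclo[5.3.0]deca-2,8-diene-1,7-diol (cis ring fusion; with its 1R,7S diastereomer) | CC1=CC[C@]2(O)C(C)=C[C@@H](O[Si](CC)(CC)CC)[C@H](CC(OC)OC)[C@@H](OCOCc3ccc4ccccc4c3)[C@]12O | intermediate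
29 | (2Z,6Z,8R,9R,10R)-9-(2,2-dimethoxyethyl)-2,6-dimethyl-10-{[(naphthalen-2-yl)methoxy]methoxy}-8-[(triethylsilyl)oxy]cyclodeca-2,6-diene-1,5-dione | COC(OC)C[C@H]1[C@H](O[Si](CC)(CC)CC)/C=C(/C)C(=O)C/C=C(/C)C(=O)[C@@H]1OCOCc2ccc3ccccc3c2 | intermediate
30 | (1R,2Z,5S,6Z,8R,9R,10R)-9-(2,2-dimethoxyethyl)-2,6-dimethyl-10-{[(naphthalen-2-yl)methoxy]methoxy}-8-[(triethylsilyl)oxy]cyclodeca-2,6-diene-1,5-diol | COC(OC)C[C@H]1[C@H](O[Si](CC)(CC)CC)/C=C(/C)[C@@H](O)C/C=C(/C)[C@@H](O)[C@@H]1OCOCc2ccc3ccccc3c2 | intermediate
31 | 1,5-bis-O-(tert-butyldimethylsilyl) ether of 30 (3S,6R,7R,8R,9R in ring locants) | COC(OC)C[C@H]1[C@H](O[Si](CC)(CC)CC)/C=C(/C)[C@@H](O[Si](C)(C)C(C)(C)C)C/C=C(/C)[C@@H](O[Si](C)(C)C(C)(C)C)[C@@H]1OCOCc2ccc3ccccc3c2 | intermediate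
32 | 2-hydroxy analogue (lactol, both C12 anomers) of lactone 33 | C1C(O)O[C@@H]2/C=C(/C)[C@@H](O[Si](C)(C)C(C)(C)C)C/C=C(/C)[C@@H](O[Si](C)(C)C(C)(C)C)[C@H](OCOCc3ccc4ccccc4c3)[C@@H]12 | intermediate
33 | (3aS,4R,5R,6Z,9S,10Z,11aR)-5,9-bis[(tert-butyldimethylsilyl)oxy]-6,10-dimethyl-4-{[(naphthalen-2-yl)methoxy]methoxy}-3a,4,5,8,9,11a-hexahydrocyclodeca[b]furan-2(3H)-one | C1C(=O)O[C@@H]2/C=C(/C)[C@@H](O[Si](C)(C)C(C)(C)C)C/C=C(/C)[C@@H](O[Si](C)(C)C(C)(C)C)[C@H](OCOCc3ccc4ccccc4c3)[C@@H]12 | intermediate
34 | lithium enolate of lactone 33 | C1=C(O[Li])O[C@@H]2/C=C(/C)[C@@H](O[Si](C)(C)C(C)(C)C)C/C=C(/C)[C@@H](O[Si](C)(C)C(C)(C)C)[C@H](OCOCc3ccc4ccccc4c3)[C@@H]12 | intermediate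
35 | 3-[(dimethylamino)methyl] derivative of lactone 33 (both C11 epimers) | CN(C)CC1C(=O)O[C@@H]2/C=C(/C)[C@@H](O[Si](C)(C)C(C)(C)C)C/C=C(/C)[C@@H](O[Si](C)(C)C(C)(C)C)[C@H](OCOCc3ccc4ccccc4c3)[C@@H]12 | intermediate
36 | 3-[(trimethylammonio)methyl] derivative of lactone 33, iodide (both C11 epimers) | C[N+](C)(C)CC1C(=O)O[C@@H]2/C=C(/C)[C@@H](O[Si](C)(C)C(C)(C)C)C/C=C(/C)[C@@H](O[Si](C)(C)C(C)(C)C)[C@H](OCOCc3ccc4ccccc4c3)[C@@H]12.[I-] | intermediate
37 | (3aS,4R,5R,6Z,9S,10Z,11aR)-5,9-bis[(tert-butyldimethylsilyl)oxy]-6,10-dimethyl-3-methylidene-4-{[(naphthalen-2-yl)methoxy]methoxy}-3a,4,5,8,9,11a-hexahydrocyclodeca[b]furan-2(3H)-one | C=C1C(=O)O[C@@H]2/C=C(/C)[C@@H](O[Si](C)(C)C(C)(C)C)C/C=C(/C)[C@@H](O[Si](C)(C)C(C)(C)C)[C@H](OCOCc3ccc4ccccc4c3)[C@@H]12 | intermediate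
38 | (3aS,4R,5R,6Z,9S,10Z,11aR)-5,9-dihydroxy-6,10-dimethyl-3-methylidene-4-{[(naphthalen-2-yl)methoxy]methoxy}-3a,4,5,8,9,11a-hexahydrocyclodeca[b]furan-2(3H)-one | C=C1C(=O)O[C@@H]2/C=C(/C)[C@@H](O)C/C=C(/C)[C@@H](O)[C@H](OCOCc3ccc4ccccc4c3)[C@@H]12 | intermediate
39 | (3aS,4R,5R,6Z,9S,10Z,11aR)-5-hydroxy-6,10-dimethyl-3-methylidene-4-{[(naphthalen-2-yl)methoxy]methoxy}-2-oxo-2,3,3a,4,5,8,9,11a-octahydrocyclodeca[b]furan-9-yl acetate | C=C1C(=O)O[C@@H]2/C=C(/C)[C@@H](OC(C)=O)C/C=C(/C)[C@@H](O)[C@H](OCOCc3ccc4ccccc4c3)[C@@H]12 | intermediate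
40 | (2R,3R)-2,3-dimethyloxirane-2-carboxylic 2,4,6-trichlorobenzoic anhydride | O=C(OC(=O)c1c(Cl)cc(Cl)cc1Cl)[C@]2(C)O[C@@H]2C | intermediate
41 | (3aS,4R,5R,6Z,9S,10Z,11aR)-9-(acetyloxy)-6,10-dimethyl-3-methylidene-4-{[(naphthalen-2-yl)methoxy]methoxy}-2-oxo-2,3,3a,4,5,8,9,11a-octahydrocyclodeca[b]furan-5-yl (2R,3R)-2,3-dimethyloxirane-2-carboxylate | C=C1C(=O)O[C@@H]2/C=C(/C)[C@@H](OC(C)=O)C/C=C(/C)[C@@H](OC(=O)[C@]3(C)O[C@@H]3C)[C@H](OCOCc3ccc4ccccc4c3)[C@@H]12 | intermediate
42 | CNP0137407.10, (3aR,4R,5R,6Z,9S,10Z,11aR)-9-(acetyloxy)-4-hydroxy-6,10-dimethyl-3-methylidene-2-oxo-2,3,3a,4,5,8,9,11a-octahydrocyclodeca[b]furan-5-yl (2R,3R)-2,3-dimethyloxirane-2-carboxylate | C=C1C(=O)O[C@@H]2/C=C(/C)[C@@H](OC(C)=O)C/C=C(/C)[C@@H](OC(=O)[C@]3(C)O[C@@H]3C)[C@H](O)[C@@H]12 | target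

## Step count and least certain steps

Total step count: 26. Longest linear sequence: 19 steps (from 8 through steps 5–11 and 15–26). The enone branch (steps 1–4) and the acid branch (steps 12–14) join at steps 15 and 25.

**Step 17 (key step).** The ditertiary diol is flanked by two trisubstituted olefins and a branched carbon, so formation of the cyclic lead diester may be slow for one of the two diastereomers. The acetic acid set free could then strip the triethylsilyl ether or the acetal, after which the exposed C6 hydroxyl would add across the ring to the new C3 carbonyl. The fallback changes the order so that the cleavage meets a substrate without acid-labile groups. It sets out from 28: aqueous acetic acid in THF should give the tricyclic lactol F1, and a Parikh–Doering oxidation (SO3·pyridine, DMSO, i-Pr2NEt, chosen because it does not attack a glycol) the tricyclic lactone diol F2. Pb(OAc)4 would then give the lactone dione F3, reduction as in step 18 the lactone diol F4, and silylation as in step 19 returns to the route at 33. This order has the same step count; it is held in reserve because it exposes the tertiary allylic diol to aqueous acid.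

**Step 15.** Facial selectivity in the addition may be poor, because the isopropenyl group is sterically at least as large as the silyloxy group, so approach syn to oxygen may compete and lead to the trans arrangement. Silyl migration from O6 to the carbanion and γ-deprotonation of 7 are lesser drains. The fallback accepts the trans series and changes the mode of cleavage. It sets out from 20 and 7: the same operations would give the trans silyl ether adduct F5 and, after methanolysis, the trans diene-diol F6. Ring-closing metathesis to the trans-fused bicyclic diol F7 remains feasible for a 5-7 system. Pb(OAc)4 in pyridine, which cleaves glycols through an open-chain lead monoester and does not need the cyclic diester, should then return to the route at 29.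

**Step 16.** Ring closure may be slow because the isopropenyl group sits on a fully substituted carbon and the vinyl group next to a silyloxy-bearing carbon, so olefin isomerisation or dimerisation through the vinyl group may take over. The fallback uses a free allylic hydroxyl to speed carbene loading and ring closure. It sets out from 27: Bu4NF buffered with AcOH should give the C6-hydroxy diene F8, metathesis the bicyclic triol F9, and Et3SiCl with imidazole, which silylates only the secondary hydroxyl, returns to the route at 28.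

**Step 18.** Facial discrimination at C9 may be insufficient, since the catalyst must tell an α-methylalkenyl group from an α-alkoxy secondary alkyl group, and ring conformation may override both reagent and Felkin–Anh preferences. The fallback separates the two reductions. It sets out from 29: the same catalyst with one equivalent of catecholborane should reduce only the less hindered C3 carbonyl to give the 3-hydroxy-9-ketone F10 (possibly in part as its transannular hemiketal). LiBH(s-Bu)3 in THF at −78 °C, a bulky non-chelating hydride that follows Felkin–Anh control from C8, should then set C9 and return to the route at 30.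

**Step 24.** Discrimination between the two allylic hydroxyls may be incomplete, leading to acetylation at C9 or at both positions. The fallback replaces direct acylation by temporary protection. It sets out from 38: t-BuMe2SiCl with imidazole in DMF, a bulkier and more discriminating electrophile, should give the 3-silyl ether F11. Yamaguchi esterification with 24 through 40 would give the 9-ester F12, HF·pyridine the 3-hydroxy 9-ester F13, and Ac2O with DMAP returns to the route at 41.

## Further compounds

F1 | step 17 | tricyclic lactol of the cis-fused bicyclic diol (O6–C12 hemiacetal; C12 anomers) | CC1=CC[C@]2(O)C(C)=C[C@H]3OC(O)C[C@@H]3[C@@H](OCOCc4ccc5ccccc5c4)[C@]12O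
F2 | step 17 | tricyclic lactone with the cis ring-fusion diol | CC1=CC[C@]2(O)C(C)=C[C@H]3OC(=O)C[C@@H]3[C@@H](OCOCc4ccc5ccccc5c4)[C@]12O
F3 | step 17 | ten-membered (Z,Z)-3,9-dione fused to the saturated lactone | C1C(=O)O[C@@H]2/C=C(/C)C(=O)C/C=C(/C)C(=O)[C@H](OCOCc3ccc4ccccc4c3)[C@@H]12
F4 | step 17 | ten-membered (3S,9R)-diol fused to the saturated lactone | C1C(=O)O[C@@H]2/C=C(/C)[C@@H](O)C/C=C(/C)[C@@H](O)[C@H](OCOCc3ccc4ccccc4c3)[C@@H]12
F5 | step 15 | trans silyl ether adduct (C9 epimer of 26) | CC1=CC[C@](O[Si](C)(C)C)(C(C)=C)[C@@]1(O)[C@H](OCOCc2ccc3ccccc3c2)[C@@H](CC(OC)OC)[C@H](O[Si](CC)(CC)CC)C=C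
F6 | step 15 | trans diene-diol (C9 epimer of 27) | CC1=CC[C@](O)(C(C)=C)[C@@]1(O)[C@H](OCOCc2ccc3ccccc3c2)[C@@H](CC(OC)OC)[C@H](O[Si](CC)(CC)CC)C=C
F7 | step 15 | trans-fused bicyclic diol (C9 epimer of 28) | CC1=CC[C@]2(O)C(C)=C[C@@H](O[Si](CC)(CC)CC)[C@H](CC(OC)OC)[C@@H](OCOCc3ccc4ccccc4c3)[C@@]12O
F8 | step 16 | C6-hydroxy diene (27 without the triethylsilyl group) | CC1=CC[C@](O)(C(C)=C)[C@]1(O)[C@H](OCOCc2ccc3ccccc3c2)[C@@H](CC(OC)OC)[C@H](O)C=C
F9 | step 16 | bicyclic triol (28 without the triethylsilyl group) | CC1=CC[C@]2(O)C(C)=C[C@@H](O)[C@H](CC(OC)OC)[C@@H](OCOCc3ccc4ccccc4c3)[C@]12O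
F10 | step 18 | (3S)-3-hydroxy-9-ketone (29 reduced at C3 only) | COC(OC)C[C@H]1[C@H](O[Si](CC)(CC)CC)/C=C(/C)[C@@H](O)C/C=C(/C)C(=O)[C@@H]1OCOCc2ccc3ccccc3c2
F11 | step 24 | 3-O-(tert-butyldimethylsilyl) ether of 38 | C=C1C(=O)O[C@@H]2/C=C(/C)[C@@H](O[Si](C)(C)C(C)(C)C)C/C=C(/C)[C@@H](O)[C@H](OCOCc3ccc4ccccc4c3)[C@@H]12
F12 | step 24 | 3-O-silyl 9-O-[(2R,3R)-2,3-dimethyloxirane-2-carbonyl] derivative of 38 | C=C1C(=O)O[C@@H]2/C=C(/C)[C@@H](O[Si](C)(C)C(C)(C)C)C/C=C(/C)[C@@H](OC(=O)[C@]3(C)O[C@@H]3C)[C@H](OCOCc3ccc4ccccc4c3)[C@@H]12
F13 | step 24 | 3-hydroxy 9-O-[(2R,3R)-2,3-dimethyloxirane-2-carbonyl] derivative of 38 | C=C1C(=O)O[C@@H]2/C=C(/C)[C@@H](O)C/C=C(/C)[C@@H](OC(=O)[C@]3(C)O[C@@H]3C)[C@H](OCOCc3ccc4ccccc4c3)[C@@H]12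
A1 | alternative 1 | 9-hydroxy-8-(triethylsilyloxy) germacranolide from closure of C9–C10 | C=C1C(=O)O[C@@H]2/C=C(/C)[C@@H](OC(C)=O)C/C=C(/C)[C@@H](O)[C@H](O[Si](CC)(CC)CC)[C@@H]12
A2 | alternative 2 | ten-membered dienol with C6 hydroxyl and C7 2-propenyl branch from the [2,3]-shift | C=C(COCc1ccc(OC)cc1)[C@H]2[C@H](O)/C=C(/C)[C@@H](O[Si](C)(C)C(C)(C)C)C/C=C(/C)[C@@H](O[Si](CC)(CC)CC)[C@@H]2O[Si](C(C)C)(C(C)C)C(C)C
A3 | alternative 3 | ten-membered 8,9-diol fused to the saturated lactone from the pinacol closure | O=C1C[C@H]2[C@H](O1)/C=C(/C)[C@@H](O[Si](C)(C)C(C)(C)C)C/C=C(/C)[C@@H](O)[C@@H]2O
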